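Ring B is closed last, by a disrotatory 6π-electrocyclisation of the 2-oxidotriene C10=C5–C6(O)=C7–C8=C9 (drimane numbering) that joins the two fully substituted carbons C9 and C10. The step exploits the cis relationship between the C10 methyl group and the C9 oxygen beside the C7=C8 bond of ring B: both are inside groups of the triene. The precursor is a ring A cyclohexenyl ketone whose α-carbon carries a 3-alkoxy-5-menthyloxybutenolide. The lactone locks the geometry of the triene terminus, and its acetal carbon, the later C12 aldehyde, is a traceless stereocentre that fixes the absolute configuration at C9 and C10.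

Key step: step 6

Remark: drimane numbering is used throughout (C4 gem-dimethyl, C10 methyl, C11 = carboxyl carbon on C9, C12 = formyl carbon on C8); the target is taken as the open aldehyde acid drawn, which should not close to a lactol because its C11 carboxyl is trans to the C10 methyl and pseudo-axial on the trans-fused ring B.

Step 1
Reactants: 1 β-cyclocitral
Product: 2 rac-1-(2,6,6-trimethylcyclohex-1-en-1-yl)ethan-1-ol
Conditions: MeMgBr, Et2O, 0 °C to rt; aq. NH4Cl
Reagents that add atoms: methylmagnesium bromide, C[Mg]Br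
Why: 1,2-Addition of the Grignard reagent to the hindered, β,β-disubstituted enal should give the allylic alcohol, whose racemic carbinol centre is removed in step 2.

Step 2
Reactants: 2 rac-1-(2,6,6-trimethylcyclohex-1-en-1-yl)ethan-1-ol
Product: 3 1-(2,6,6-trimethylcyclohex-1-en-1-yl)ethan-1-one
Conditions: Dess–Martin periodinane, NaHCO3, CH2Cl2, rt
Reagents that add atoms: none
Why: Dess–Martin oxidation converts the secondary allylic alcohol into the methyl ketone under buffered conditions that leave the tetrasubstituted alkene in place and creates no stereocentre.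

Step 3
Reactants: 3 1-(2,6,6-trimethylcyclohex-1-en-1-yl)ethan-1-one; 4 (5R)-5-[(1R,2S,5R)-menthyloxy]furan-2(5H)-one
Product: 7 (3R,4R,5R)-3-hydroxy-5-[(1R,2S,5R)-menthyloxy]-4-[2-oxo-2-(2,6,6-trimethylcyclohex-1-en-1-yl)ethyl]dihydrofuran-2(3H)-one, via lithium enolate 5 (not isolated), via lactone enolate 6 (not isolated)
Conditions: LDA, THF, −78 °C; add 4, −78 °C; then 3-phenyl-2-(phenylsulfonyl)oxaziridine, −78 to −40 °C; aq. NH4Cl
Reagents that add atoms: 3-phenyl-2-(phenylsulfonyl)oxaziridine, O=S(=O)(c1ccccc1)N1OC1c1ccccc1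
Why: Kinetic deprotonation at the methyl group gives enolate 5, whose Michael addition to the butenolide anti to the C5 menthyloxy group gives lactone enolate 6, and electrophilic hydroxylation by the oxaziridine anti to the new side chain gives the 3,4-trans-4,5-trans lactone (tandem conjugate addition–enolate oxidation); the two new centres become sp2 in step 4, so only the retained acetal centre matters.

Step 4
Reactants: 7 (3R,4R,5R)-3-hydroxy-5-[(1R,2S,5R)-menthyloxy]-4-[2-oxo-2-(2,6,6-trimethylcyclohex-1-en-1-yl)ethyl]dihydrofuran-2(3H)-one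
Product: 9 (5R)-3-hydroxy-5-[(1R,2S,5R)-menthyloxy]-4-[2-oxo-2-(2,6,6-trimethylcyclohex-1-en-1-yl)ethyl]furan-2(5H)-one, via keto lactone 8 (not isolated)
Conditions: Dess–Martin periodinane, NaHCO3, CH2Cl2, 0 °C to rt
Reagents that add atoms: none
Why: Dess–Martin oxidation of the secondary α-hydroxy lactone gives the α-keto lactone 8, which should tautomerise to the conjugated 3-hydroxybutenolide (isotetronic acid) form, so that the future C8 and C9 become sp2 and the acetal carbon is the only stereocentre left in the ring.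

Step 5
Reactants: 9 (5R)-3-hydroxy-5-[(1R,2S,5R)-menthyloxy]-4-[2-oxo-2-(2,6,6-trimethylcyclohex-1-en-1-yl)ethyl]furan-2(5H)-one
Product: 10 (5R)-3-(4-methoxybenzyloxy)-5-[(1R,2S,5R)-menthyloxy]-4-[2-oxo-2-(2,6,6-trimethylcyclohex-1-en-1-yl)ethyl]furan-2(5H)-one
Conditions: 4-methoxybenzyl alcohol, PPh3, DIAD, THF, 0 °C
Reagents that add atoms: 4-methoxybenzyl alcohol, COc1ccc(CO)cc1
Why: Mitsunobu etherification of the acidic enol hydroxyl under neutral conditions should give the enol ether without epimerising the acetal centre, which blocks C8 as a nucleophile and makes C9 the alkoxy-bearing terminus needed in step 6.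

Step 6
Reactants: 10 (5R)-3-(4-methoxybenzyloxy)-5-[(1R,2S,5R)-menthyloxy]-4-[2-oxo-2-(2,6,6-trimethylcyclohex-1-en-1-yl)ethyl]furan-2(5H)-one
Product: 13 (5R,9R,10S,12R)-12-[(1R,2S,5R)-menthyloxy]-9-(4-methoxybenzyloxy)-6-oxo-5β-drim-7-en-11,12-olide (cis-fused decalin), via trienolate 11 (not isolated), via cyclised enolate 12 (not isolated)
Conditions: DBU (0.2 equiv), PhMe (0.02 M), 70 °C
Reagents that add atoms: none
Why: DBU removes the doubly activated C7–H of 10 (α to the ketone and vinylogous γ-position of the butenolide) to give the 2-oxidotriene 11 (C10=C5–C6(O−)=C7–C8=C9), in which rotation about C6–C7 is easy, so the isomer with C5 and C8 cis is always available. Thermal disrotatory 6π-electrocyclisation (oxyanion-accelerated; in valence-bond terms a 6-endo-trig vinylogous Michael addition of C9 to the enone carbon C10) then forms the C9–C10 bond and ring B, the closest known reaction type being the anion-accelerated electrocyclisation of 2-oxidohexatrienes to cyclohexadienolates. Because the butenolide ring holds the C9 oxygen cis to C7 and the C10 methyl is necessarily cis to C6, both are inside groups and disrotation places them cis across the new bond, which is the C10-methyl/C9-oxygen relationship of the target. The new bond should form on the butenolide face anti to the C12 menthyloxy group, which sits beside the coiling C7–C6–C5 arm and the C4 gem-dimethyl group, so the (12R) acetal centre should fix C9 as R and thereby C10 as S. The less stabilised enolate 12 is protonated at C5 by DBU-H+ or by 10, which drives the reaction with sub-stoichiometric base, and only the cis ring fusion can result because a lactone fused at C8–C9 next to the C7=C8 bond cannot span a trans-decalin (C5 is corrected in step 7). The selectivity needed is C9–C10 closure without epimerisation at C12, which the much higher acidity of C7–H than of C12–H and the ring-locked terminus geometry (lactone carbonyl held away from the enolate oxygen) should secure.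

Step 7
Reactants: 13 (5R,9R,10S,12R)-12-[(1R,2S,5R)-menthyloxy]-9-(4-methoxybenzyloxy)-6-oxo-5β-drim-7-en-11,12-olide
Product: 15 (5S,9R,10S)-9-(4-methoxybenzyloxy)-6,12-dioxodrim-7-en-11-oic acid, via cis-fused carboxylate 14 (not isolated)
Conditions: LiOH, THF/H2O (3:1), rt to 40 °C; then 1 M HCl to pH 3, 0 °C
Reagents that add atoms: lithium hydroxide, [Li+].[OH-]
Why: Saponification of the pseudo-ester opens the lactone irreversibly to the C11 carboxylate and the C12 aldehyde with loss of menthoxide (14), after which enolisation of the C6 ketone lets C5 epimerise to the more stable trans-fused decalin (5α-H), and the acid obtained on acidification cannot re-close because a C8–C9-fused lactol is incompatible with the trans ring fusion.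

Step 8
Reactants: 15 (5S,9R,10S)-9-(4-methoxybenzyloxy)-6,12-dioxodrim-7-en-11-oic acid
Product: 16 (5S,9R,10S)-12,12-dimethoxy-9-(4-methoxybenzyloxy)-6-oxodrim-7-en-11-oic acid
Conditions: HC(OMe)3, PPTS (cat.), MeOH, rt
Reagents that add atoms: trimethyl orthoformate, COC(OC)OC; methanol, CO
Why: Acid-catalysed acetalisation with trimethyl orthoformate protects the electron-poor enal chemoselectively over the hindered, conjugated C6 ketone and the hindered C11 acid, and changes no stereocentre.

Step 9
Reactants: 16 (5S,9R,10S)-12,12-dimethoxy-9-(4-methoxybenzyloxy)-6-oxodrim-7-en-11-oic acid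
Product: 17 (5S,6R,9R,10S)-6-hydroxy-12,12-dimethoxy-9-(4-methoxybenzyloxy)drim-7-en-11-oic acid
Conditions: NaBH4 (excess), CeCl3·7H2O, MeOH, −20 to 0 °C; pH 5 phosphate buffer
Reagents that add atoms: none
Why: Luche 1,2-reduction should deliver hydride to C6 from the α-face, because the β-face is screened by the axial C10 methyl and the β-methyl on C4, giving the 6β (6R) allylic alcohol.

Step 10
Reactants: 18 (2E,4E)-hexa-2,4-dienal; 19 malonic acid
Product: 20 (2E,4E,6E)-octa-2,4,6-trienoic acid
Conditions: pyridine, piperidine (cat.), 90 °C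
Reagents that add atoms: none
Why: Knoevenagel–Doebner condensation with decarboxylation extends the dienal by two carbons and should give the new C2=C3 double bond as the E isomer under thermodynamic control.

Step 11
Reactants: 17 (5S,6R,9R,10S)-6-hydroxy-12,12-dimethoxy-9-(4-methoxybenzyloxy)drim-7-en-11-oic acid; 20 (2E,4E,6E)-octa-2,4,6-trienoic acid
Product: 22 (5S,6R,9R,10S)-12,12-dimethoxy-9-(4-methoxybenzyloxy)-6-[(2E,4E,6E)-octa-2,4,6-trienoyloxy]drim-7-en-11-oic acid, via mixed anhydride 21 (not isolated)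
Conditions: 20 (3 equiv), 2,4,6-trichlorobenzoyl chloride, Et3N, PhMe, rt; then 17, DMAP, PhMe, rt to 40 °C; aq. NaHCO3 work-up
Reagents that add atoms: none
Why: Yamaguchi esterification through mixed anhydride 21 and its acylpyridinium ion acylates the secondary allylic 6β-hydroxyl with retention at C6, while any mixed anhydride formed at the very hindered C11 acid is expected to revert on bicarbonate work-up.

Step 12
Reactants: 22 (5S,6R,9R,10S)-12,12-dimethoxy-9-(4-methoxybenzyloxy)-6-[(2E,4E,6E)-octa-2,4,6-trienoyloxy]drim-7-en-11-oic acid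
Product: 23 (5S,6R,9R,10S)-9-hydroxy-6-[(2E,4E,6E)-octa-2,4,6-trienoyloxy]-12-oxodrim-7-en-11-oic acid (CNP0234478.3)
Conditions: TFA/CH2Cl2 (1:9), anisole (5 equiv), 0 °C; then THF/H2O (4:1), 0 °C to rt
Reagents that add atoms: water, O
Why: Trifluoroacetic acid ionises the 4-methoxybenzyl ether (cation trapped by anisole) and, once water is added, hydrolyses the allylic dimethyl acetal to the conjugated aldehyde, conditions under which the allylic trienoate and all four stereocentres should be unaffected.

Compound list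

1 | β-cyclocitral (2,6,6-trimethylcyclohex-1-ene-1-carbaldehyde) | CC1=C(C=O)C(C)(C)CCC1 | starting material
2 | rac-1-(2,6,6-trimethylcyclohex-1-en-1-yl)ethan-1-ol | CC(O)C1=C(C)CCCC1(C)C | intermediate
3 | 1-(2,6,6-trimethylcyclohex-1-en-1-yl)ethan-1-one | CC(=O)C1=C(C)CCCC1(C)C | intermediate
4 | (5R)-5-[(1R,2S,5R)-menthyloxy]furan-2(5H)-one | O=C1C=C[C@H](O[C@@H]2C[C@H](C)CC[C@H]2C(C)C)O1 | starting material
5 | lithium enolate of 3 (lithium 1-(2,6,6-trimethylcyclohex-1-en-1-yl)ethenolate; not isolated) | C=C(O[Li])C1=C(C)CCCC1(C)C | intermediate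
6 | lactone enolate: lithium enolate of the (4R,5R) Michael adduct of 5 and 4 (not isolated) | [Li]OC1=C[C@@H](CC(=O)C2=C(C)CCCC2(C)C)[C@H](O[C@@H]3C[C@H](C)CC[C@H]3C(C)C)O1 | intermediate
7 | (3R,4R,5R)-3-hydroxy-5-[(1R,2S,5R)-menthyloxy]-4-[2-oxo-2-(2,6,6-trimethylcyclohex-1-en-1-yl)ethyl]dihydrofuran-2(3H)-one | O=C1[C@H](O)[C@@H](CC(=O)C2=C(C)CCCC2(C)C)[C@H](O[C@@H]3C[C@H](C)CC[C@H]3C(C)C)O1 | intermediate
8 | keto lactone: (4S,5R)-5-[(1R,2S,5R)-menthyloxy]-4-[2-oxo-2-(2,6,6-trimethylcyclohex-1-en-1-yl)ethyl]dihydrofuran-2,3-dione (not isolated) | O=C1C(=O)[C@@H](CC(=O)C2=C(C)CCCC2(C)C)[C@H](O[C@@H]3C[C@H](C)CC[C@H]3C(C)C)O1 | intermediate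
9 | (5R)-3-hydroxy-5-[(1R,2S,5R)-menthyloxy]-4-[2-oxo-2-(2,6,6-trimethylcyclohex-1-en-1-yl)ethyl]furan-2(5H)-one | O=C1C(O)=C(CC(=O)C2=C(C)CCCC2(C)C)[C@H](O[C@@H]3C[C@H](C)CC[C@H]3C(C)C)O1 | intermediate
10 | (5R)-3-(4-methoxybenzyloxy)-5-[(1R,2S,5R)-menthyloxy]-4-[2-oxo-2-(2,6,6-trimethylcyclohex-1-en-1-yl)ethyl]furan-2(5H)-one | O=C1C(OCc2ccc(OC)cc2)=C(CC(=O)C3=C(C)CCCC3(C)C)[C@H](O[C@@H]4C[C@H](C)CC[C@H]4C(C)C)O1 | intermediate
11 | trienolate: DBU-H+ salt of the 2-oxidotriene from 10 (C6=C7 geometry mobile; not isolated) | [O-]C(=CC1=C(OCc2ccc(OC)cc2)C(=O)O[C@H]1O[C@@H]3C[C@H](C)CC[C@H]3C(C)C)C4=C(C)CCCC4(C)C.C1CCC2=[NH+]CCCN2CC1 | intermediate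
12 | cyclised enolate: DBU-H+ salt of the (9R,10S,12R) ring B dienolate C5=C6(O−)–C7=C8 (not isolated) | [O-]C1=C2C(C)(C)CCC[C@]2(C)[C@]3(OCc4ccc(OC)cc4)C(=O)O[C@@H](O[C@@H]5C[C@H](C)CC[C@H]5C(C)C)C3=C1.C1CCC2=[NH+]CCCN2CC1 | intermediate
13 | (5R,9R,10S,12R)-12-[(1R,2S,5R)-menthyloxy]-9-(4-methoxybenzyloxy)-6-oxo-5β-drim-7-en-11,12-olide (cis-fused decalin) | O=C1C=C2[C@H](O[C@@H]3C[C@H](C)CC[C@H]3C(C)C)OC(=O)[C@@]2(OCc5ccc(OC)cc5)[C@@]4(C)CCCC(C)(C)[C@@H]14 | intermediate
14 | cis-fused carboxylate: lithium (5R,9R,10S)-9-(4-methoxybenzyloxy)-6,12-dioxo-5β-drim-7-en-11-oate (not isolated) | O=C1C=C(C=O)[C@@](OCc3ccc(OC)cc3)(C(=O)[O-])[C@@]2(C)CCCC(C)(C)[C@@H]12.[Li+] | intermediate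
15 | (5S,9R,10S)-9-(4-methoxybenzyloxy)-6,12-dioxodrim-7-en-11-oic acid | O=C1C=C(C=O)[C@@](OCc3ccc(OC)cc3)(C(=O)O)[C@@]2(C)CCCC(C)(C)[C@H]12 | intermediate
16 | (5S,9R,10S)-12,12-dimethoxy-9-(4-methoxybenzyloxy)-6-oxodrim-7-en-11-oic acid | O=C1C=C(C(OC)OC)[C@@](OCc3ccc(OC)cc3)(C(=O)O)[C@@]2(C)CCCC(C)(C)[C@H]12 | intermediate
17 | (5S,6R,9R,10S)-6-hydroxy-12,12-dimethoxy-9-(4-methoxybenzyloxy)drim-7-en-11-oic acid | O[C@@H]1C=C(C(OC)OC)[C@@](OCc3ccc(OC)cc3)(C(=O)O)[C@@]2(C)CCCC(C)(C)[C@H]12 | intermediate
18 | (2E,4E)-hexa-2,4-dienal | C/C=C/C=C/C=O | starting material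
19 | malonic acid | OC(=O)CC(=O)O | starting material
20 | (2E,4E,6E)-octa-2,4,6-trienoic acid | C/C=C/C=C/C=C/C(=O)O | intermediate
21 | mixed anhydride: (2E,4E,6E)-octa-2,4,6-trienoic 2,4,6-trichlorobenzoic anhydride (not isolated) | C/C=C/C=C/C=C/C(=O)OC(=O)c1c(Cl)cc(Cl)cc1Cl | intermediate
22 | (5S,6R,9R,10S)-12,12-dimethoxy-9-(4-methoxybenzyloxy)-6-[(2E,4E,6E)-octa-2,4,6-trienoyloxy]drim-7-en-11-oic acid | C/C=C/C=C/C=C/C(=O)O[C@@H]1C=C(C(OC)OC)[C@@](OCc3ccc(OC)cc3)(C(=O)O)[C@@]2(C)CCCC(C)(C)[C@H]12 | intermediate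
23 | (5S,6R,9R,10S)-9-hydroxy-6-[(2E,4E,6E)-octa-2,4,6-trienoyloxy]-12-oxodrim-7-en-11-oic acid (CNP0234478.3) | C/C=C/C=C/C=C/C(=O)O[C@@H]1C=C(C=O)[C@@](O)(C(=O)O)[C@@]2(C)CCCC(C)(C)[C@H]12 | target

Total step count: 12 steps.
Longest linear sequence: 11 steps (steps 1–9, 11 and 12; step 10 prepares the side-chain acid).

Steps most likely to fail

1. Step 6 (key step). Ring closure between the two fully substituted termini may be slower than base-mediated loss of configuration at the C12 acetal centre of 10 (which would erode facial control), or the stabilised open trienolate may simply be recovered.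

2. Step 3. Proton transfer from the acidic ketone α-CH2 of the Michael adduct to the lactone enolate may outrun oxygen transfer, or the enolate may add to the sulfonimine by-product. Fallback, from 3 and back to the route at 7: LDA/TMSCl converts 3 into the trimethylsilyl enol ether F1. Mukaiyama–Michael addition of F1 to 4 in LiClO4/Et2O with silyl transfer gives the lactone silyl ketene acetal F2, which cannot equilibrate by proton transfer. Rubottom oxidation (mCPBA, NaHCO3, CH2Cl2; then aqueous citric acid), anti to the side chain, should then deliver 7.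

3. Step 11. Acylation of the axial 6β-hydroxyl, flanked by the C4 and C10 methyl groups, may be slow, and the free C11 acid may divert the activated trienoate. Fallback, from 17 and back to the route at 22: esterification with the small diethylphosphonoacetic acid (DCC, CH2Cl2; a reactive phosphonoketene-type acylating agent) gives the 6-O-phosphonoacetate F3. Horner–Wadsworth–Emmons olefination of F3 with (2E,4E)-hexa-2,4-dienal 18 (LiCl, DBU, MeCN) then builds the all-E trienoate on the hindered oxygen and gives 22.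

Further compounds
F1 | step 3 | trimethylsilyl enol ether of 3 | C=C(O[Si](C)(C)C)C1=C(C)CCCC1(C)C
F2 | step 3 | (4R,5R) lactone trimethylsilyl ketene acetal from F1 and 4 | C[Si](C)(C)OC1=C[C@@H](CC(=O)C2=C(C)CCCC2(C)C)[C@H](O[C@@H]3C[C@H](C)CC[C@H]3C(C)C)O1
F3 | step 11 | (5S,6R,9R,10S)-6-[(diethoxyphosphoryl)acetoxy]-12,12-dimethoxy-9-(4-methoxybenzyloxy)drim-7-en-11-oic acid | CCOP(=O)(OCC)CC(=O)O[C@@H]1C=C(C(OC)OC)[C@@](OCc3ccc(OC)cc3)(C(=O)O)[C@@]2(C)CCCC(C)(C)[C@H]12
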